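**Plan**

- Retrosynthesis: the two aryl O–CH3 bonds are cut first, then the C1–C2 bond of ring A, which opens the ring to a 3,5,7-triketo decanoate that already carries ring B.
- Further cuts: the chain C4–CH2(aryl) bond (enolate benzylation), the chain C4–C5 bond (enolate acylation by a ketal-masked 3-oxohexanoyl unit), and on ring B the C–CH2Br and C–butanoyl bonds.
- Forward: ring B is the ring of 2,5-dimethylresorcinol and receives its butanoyl group and a bromomethyl handle; the keto ester chain is built separately, joined to ring B by C-benzylation, and ring A is closed in the penultimate step.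
- Enabling feature: in ring A the oxygenated C2, C4 and C6 alternate with C1 (butanoyl), C3 (gem-dimethyl) and C5 (CH2 bridge), which is a head-to-tail folded triketo ester with a 2,2-dimethyl ester terminus.
- Stereochemistry: the target is achiral; the one stereocenter on the way (chain C4 of 12 and 13) is racemic and disappears on ring closure.

Key step: step 9

Remark: ring A of the target is drawn as one enol tautomer of a rapidly equilibrating acyl trione, and methyl 2,2-dimethyl-3-oxobutanoate (9) is taken as a purchasable starting material.

Step 1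
Reactants: 1 2,5-dimethylbenzene-1,3-diol (2,5-dimethylresorcinol); 2 butanoyl chloride
Product: 3 1-(2,4-dihydroxy-3,6-dimethylphenyl)butan-1-one
Conditions: AlCl3, PhNO2, 0 °C to 50 °C; then ice/aq. HCl
Reagents that add atoms: none
Why: Friedel–Crafts acylation of the free resorcinol should occur at C4, which is ortho and para to the two hydroxyls and equivalent to C6 by symmetry, so a single ketone is expected and the first acyl group deactivates the ring towards a second.

Step 2
Reactants: 3 1-(2,4-dihydroxy-3,6-dimethylphenyl)butan-1-one
Product: 4 1-(2,4-dimethoxy-3,6-dimethylphenyl)butan-1-one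
Conditions: MeI (excess), K2CO3, DMF, 60 °C
Reagents that add atoms: iodomethane, CI
Why: Williamson O-methylation of both phenoxides should go to completion in warm DMF, where carbonate is basic enough to free the hydroxyl that is hydrogen-bonded to the ketone but too weak to enolize the ketone.

Step 3
Reactants: 4 1-(2,4-dimethoxy-3,6-dimethylphenyl)butan-1-one
Product: 5 1-[3-(bromomethyl)-4,6-dimethoxy-2,5-dimethylphenyl]butan-1-one
Conditions: (CH2O)n, 33% HBr in AcOH, 40 °C
Reagents that add atoms: formaldehyde (as paraformaldehyde), C=O; hydrogen bromide, Br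
Why: Blanc-type bromomethylation is an electrophilic aromatic substitution that can only take place at the one unsubstituted ring carbon, which is ortho to one methoxy group and para to the other, and the fully substituted product cannot be alkylated further on its own ring.

Step 4
Reactants: 6 ethyl 3-oxohexanoate
Product: 7 ethyl 2-(2-propyl-1,3-dioxolan-2-yl)acetate
Conditions: HOCH2CH2OH, p-TsOH (cat.), toluene, reflux with azeotropic removal of water
Reagents that add atoms: ethane-1,2-diol, OCCO
Why: Acid-catalysed ketalization of the ketone of a beta-keto ester, driven by removal of water, masks the future C7 carbonyl and removes the acidity of the methylene beside it.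

Step 5
Reactants: 7 ethyl 2-(2-propyl-1,3-dioxolan-2-yl)acetate
Product: 8 2-(2-propyl-1,3-dioxolan-2-yl)acetic acid
Conditions: LiOH, THF/H2O, rt; then cold aq. HCl to pH 4
Reagents that add atoms: lithium hydroxide (hydroxide oxygen), [Li+].[OH-]
Why: Saponification of the ethyl ester leaves the base-stable dioxolane untouched, and a cold, weakly acidic work-up should keep the ketal intact.

Step 6
Reactants: 8 2-(2-propyl-1,3-dioxolan-2-yl)acetic acid; 9 methyl 2,2-dimethyl-3-oxobutanoate
Product: 11 methyl 2,2-dimethyl-3,5-dioxo-6-(2-propyl-1,3-dioxolan-2-yl)hexanoate, via acyl imidazolide 10 (not isolated)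
Conditions: 8, 1,1'-carbonyldiimidazole, THF, rt; then added to 9 and LiN(SiMe3)2 (3.2 equiv each), THF, –78 °C to –30 °C; aq. NH4Cl
Reagents that add atoms: 1,1'-carbonyldiimidazole, O=C(n1ccnc1)n1ccnc1 (imidazolyl group of intermediate 10 only; nothing from it remains in 11)
Why: Crossed Claisen C-acylation of the kinetic lithium enolate of 9, whose methyl group is its only enolizable position, by an acyl imidazolide should give the 1,3-diketone, with the excess enolate absorbing the protons of imidazole and of the diketone formed.

Step 7
Reactants: 11 methyl 2,2-dimethyl-3,5-dioxo-6-(2-propyl-1,3-dioxolan-2-yl)hexanoate; 5 1-[3-(bromomethyl)-4,6-dimethoxy-2,5-dimethylphenyl]butan-1-one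
Product: 12 racemic methyl 4-[(3-butanoyl-4,6-dimethoxy-2,5-dimethylphenyl)methyl]-2,2-dimethyl-3,5-dioxo-6-(2-propyl-1,3-dioxolan-2-yl)hexanoate
Conditions: K2CO3, Bu4NI (cat.), acetone, 50 °C
Reagents that add atoms: none
Why: C-alkylation of the potassium enolate of the 1,3-diketone at C4, the only doubly activated carbon of 11, by the reactive benzylic bromide should proceed under carbonate conditions that spare the aryl ketone, the ester and the ketal, and the new C4 stereocenter is formed racemic and is of no consequence.

Step 8
Reactants: 12 racemic methyl 4-[(3-butanoyl-4,6-dimethoxy-2,5-dimethylphenyl)methyl]-2,2-dimethyl-3,5-dioxo-6-(2-propyl-1,3-dioxolan-2-yl)hexanoate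
Product: 13 racemic methyl 4-[(3-butanoyl-4,6-dimethoxy-2,5-dimethylphenyl)methyl]-2,2-dimethyl-3,5,7-trioxodecanoate
Conditions: 1 M aq. HCl, THF, rt
Reagents that add atoms: water, O
Why: Acid-catalysed ketal hydrolysis should be easy here because the liberated triketone is stabilized by enolization, while the hindered methyl ester and the aryl methyl ethers are stable to dilute acid at room temperature.

Step 9
Reactants: 13 racemic methyl 4-[(3-butanoyl-4,6-dimethoxy-2,5-dimethylphenyl)methyl]-2,2-dimethyl-3,5,7-trioxodecanoate
Product: 14 2-butanoyl-6-[(3-butanoyl-4,6-dimethoxy-2,5-dimethylphenyl)methyl]-3,5-dihydroxy-4,4-dimethylcyclohexa-2,5-dien-1-one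
Conditions: NaOMe (4 equiv), MeOH, 0 °C to reflux; then cold 1 M aq. HCl
Reagents that add atoms: none
Why: Methoxide removes a proton from chain C6, the methylene between the C5 and C7 ketones (ring A C1), and this enolate adds to the C1 methyl ester carbonyl (ring A C2), after which the tetrahedral intermediate expels methoxide and the C1–C2 bond of ring A is in place. The closest known reaction is the Claisen (Dieckmann-type) cyclization of 3,5,7-triketo esters to acylphloroglucinols, held here at the non-aromatic trione level by the quaternary carbon. Ring A closes in the 6-exo-trig mode, and the gem-dimethyl group at chain C2 favours the folded conformer (Thorpe–Ingold effect). No stereocenter is formed, and the racemic C4 center of 13 is erased because it becomes the sp2 C5 of the enolized ring. The step needs acylation at carbon by the right carbanion: chain C2 has no hydrogen and so cannot start an aldol folding to an aromatic ring, the other doubly activated carbon C4 would have to close a four-membered ring, the C8 and aryl ketone methylenes are only singly activated and stay protonated in methanolic methoxide, and an enol lactone from O-acylation would be reopened by methoxide. The product is a strongly acidic enolized triketone that is converted into its dianion, which should make the closure irreversible and protect the ring carbonyls from retro-Claisen attack.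

Step 10
Reactants: 14 2-butanoyl-6-[(3-butanoyl-4,6-dimethoxy-2,5-dimethylphenyl)methyl]-3,5-dihydroxy-4,4-dimethylcyclohexa-2,5-dien-1-one
Product: 15 2-butanoyl-6-[(3-butanoyl-4,6-dihydroxy-2,5-dimethylphenyl)methyl]-3,5-dihydroxy-4,4-dimethylcyclohexa-2,5-dien-1-one (CNP0295128.0)
Conditions: BBr3 (8 equiv), CH2Cl2, –78 °C to 0 °C; then ice water
Reagents that add atoms: none
Why: Lewis acid ether cleavage by BBr3 (boron binds the ether oxygen and bromide attacks the methyl group in an SN2 step) should remove both aryl methyl groups, helped at the methoxy group ortho to the ring B ketone by chelation, while ring A is held as a boron chelate at low temperature and is released with the phenols on hydrolysis.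

**Compound list**

1 | 2,5-dimethylbenzene-1,3-diol (2,5-dimethylresorcinol) | Cc1cc(O)c(C)c(O)c1 | starting material
2 | butanoyl chloride | CCCC(Cl)=O | starting material
3 | 1-(2,4-dihydroxy-3,6-dimethylphenyl)butan-1-one | CCCC(=O)c1c(C)cc(O)c(C)c1O | intermediate
4 | 1-(2,4-dimethoxy-3,6-dimethylphenyl)butan-1-one | CCCC(=O)c1c(C)cc(OC)c(C)c1OC | intermediate
5 | 1-[3-(bromomethyl)-4,6-dimethoxy-2,5-dimethylphenyl]butan-1-one | CCCC(=O)c1c(C)c(CBr)c(OC)c(C)c1OC | intermediate
6 | ethyl 3-oxohexanoate | CCCC(=O)CC(=O)OCC | starting material
7 | ethyl 2-(2-propyl-1,3-dioxolan-2-yl)acetate | CCCC1(CC(=O)OCC)OCCO1 | intermediate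
8 | 2-(2-propyl-1,3-dioxolan-2-yl)acetic acid | CCCC1(CC(=O)O)OCCO1 | intermediate
9 | methyl 2,2-dimethyl-3-oxobutanoate | CC(=O)C(C)(C)C(=O)OC | starting material
10 | 1-(1H-imidazol-1-yl)-2-(2-propyl-1,3-dioxolan-2-yl)ethan-1-one (acyl imidazolide, not isolated) | CCCC1(CC(=O)n2ccnc2)OCCO1 | intermediate
11 | methyl 2,2-dimethyl-3,5-dioxo-6-(2-propyl-1,3-dioxolan-2-yl)hexanoate | CCCC1(CC(=O)CC(=O)C(C)(C)C(=O)OC)OCCO1 | intermediate
12 | racemic methyl 4-[(3-butanoyl-4,6-dimethoxy-2,5-dimethylphenyl)methyl]-2,2-dimethyl-3,5-dioxo-6-(2-propyl-1,3-dioxolan-2-yl)hexanoate | CCCC1(CC(=O)C(Cc2c(C)c(C(=O)CCC)c(OC)c(C)c2OC)C(=O)C(C)(C)C(=O)OC)OCCO1 | intermediate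
13 | racemic methyl 4-[(3-butanoyl-4,6-dimethoxy-2,5-dimethylphenyl)methyl]-2,2-dimethyl-3,5,7-trioxodecanoate | CCCC(=O)CC(=O)C(Cc1c(C)c(C(=O)CCC)c(OC)c(C)c1OC)C(=O)C(C)(C)C(=O)OC | intermediate
14 | 2-butanoyl-6-[(3-butanoyl-4,6-dimethoxy-2,5-dimethylphenyl)methyl]-3,5-dihydroxy-4,4-dimethylcyclohexa-2,5-dien-1-one (achiral) | CCCC(=O)C1=C(O)C(C)(C)C(O)=C(Cc2c(C)c(C(=O)CCC)c(OC)c(C)c2OC)C1=O | intermediate
15 | 2-butanoyl-6-[(3-butanoyl-4,6-dihydroxy-2,5-dimethylphenyl)methyl]-3,5-dihydroxy-4,4-dimethylcyclohexa-2,5-dien-1-one (achiral) | CCCC(=O)C1=C(O)C(C)(C)C(O)=C(Cc2c(C)c(C(=O)CCC)c(O)c(C)c2O)C1=O | target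

**Step count**

Total: 10 steps. Longest linear sequence: 7 steps (steps 4 to 10 from 6, or steps 1 to 3 and 7 to 10 from 1).

**Steps most likely to fail**

Step 9. Methoxide may add to the hindered C3 ketone of 13, which has a quaternary carbon on one side, so that the chain fragments by retro-Claisen scission faster than it cyclizes. Closure through an enol oxygen may also divert material to lactone or pyranone products that do not return to the carbocycle. The fallback takes ring A from an aromatic precursor instead of closing it from the chain; it sets out from 2 and 5 and comes back at 14. Commercial benzene-1,3,5-triol is acylated with 2 (AlCl3, PhNO2) to give 1-(2,4,6-trihydroxyphenyl)butan-1-one F1. Dearomatizing double C-methylation (MeI, NaOMe, MeOH) then gives 2-butanoyl-3,5-dihydroxy-4,4-dimethylcyclohexa-2,5-dien-1-one F2. Its sodium enolate is C-benzylated at the one free ring carbon with bromide 5 (NaOMe, MeOH), which gives 14.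

Step 6. The enolate may act as a base towards the CH2 of the acyl imidazolide, the dioxolane may open by beta-elimination, or acylation may take place on the enolate oxygen. The fallback makes the C4–C5 bond by aldol addition and installs the ketone by oxidation; it sets out from 7 and comes back at 11. Reduction of 7 with i-Bu2AlH (CH2Cl2, –78 °C) gives 2-(2-propyl-1,3-dioxolan-2-yl)acetaldehyde F3. Aldol addition of the lithium enolate of 9 (LiN(SiMe3)2, THF, –78 °C) gives racemic methyl 5-hydroxy-2,2-dimethyl-3-oxo-6-(2-propyl-1,3-dioxolan-2-yl)hexanoate F4. Oxidation with Dess–Martin periodinane (CH2Cl2, rt) then gives 11.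

Step 3. Substitution may be slow because the open position lies between a methoxy and a methyl group on a ring that carries a ketone, so that ether cleavage by HBr or attack of the benzylic bromide on unreacted 4 can compete. The fallback brings the carbon in at the aldehyde level with a stronger electrophile and then adjusts it; it sets out from 4 and comes back at 5. Formylation with Cl2CHOMe and TiCl4 (CH2Cl2, 0 °C) gives 3-butanoyl-4,6-dimethoxy-2,5-dimethylbenzaldehyde F5. Aldehyde-selective reduction (NaBH4, EtOH, –40 °C) gives 1-[3-(hydroxymethyl)-4,6-dimethoxy-2,5-dimethylphenyl]butan-1-one F6. Treatment with 33% HBr in AcOH at room temperature converts the benzylic alcohol into 5.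

**Further compounds**

F1 | step 9 | 1-(2,4,6-trihydroxyphenyl)butan-1-one | CCCC(=O)c1c(O)cc(O)cc1O
F2 | step 9 | 2-butanoyl-3,5-dihydroxy-4,4-dimethylcyclohexa-2,5-dien-1-one | CCCC(=O)C1=C(O)C(C)(C)C(O)=CC1=O
F3 | step 6 | 2-(2-propyl-1,3-dioxolan-2-yl)acetaldehyde | CCCC1(CC=O)OCCO1
F4 | step 6 | racemic methyl 5-hydroxy-2,2-dimethyl-3-oxo-6-(2-propyl-1,3-dioxolan-2-yl)hexanoate | CCCC1(CC(O)CC(=O)C(C)(C)C(=O)OC)OCCO1
F5 | step 3 | 3-butanoyl-4,6-dimethoxy-2,5-dimethylbenzaldehyde | CCCC(=O)c1c(C)c(C=O)c(OC)c(C)c1OC
F6 | step 3 | 1-[3-(hydroxymethyl)-4,6-dimethoxy-2,5-dimethylphenyl]butan-1-one | CCCC(=O)c1c(C)c(CO)c(OC)c(C)c1OC
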